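The readings were generated by integration on assumed constants; noise was put on by code.

If each coupling partner simply makes one target, says my colleague, then the coupling partner is the limiting reagent and the flask ends at 50.0% target, with the same conversion.

| flask | substrate | coupling partner | remark | time |
|---|---|---|---|---|
| elm | 0.050 M | 0.013 M | run made earlier |  |
| cedar | 0.050 M | 0.050 M | run made earlier |  |
| maple | 0.075 M | 0.025 M | run made earlier |  |
| flask | 0.050 M | 0.0250 M |  | 6.0 d |

| run | time / d | substrate / % | target / % |
|---|---|---|---|
| elm | 0.500 | 78.2 | 19.0 |
| elm | 1.67 | 77.7 | 19.6 |
| elm | 3.00 | 77.6 | 20.4 |
| elm | 4.00 | 76.9 | 20.2 |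
| elm | 6.00 | 77.4 | 19.9 |
| cedar | 0.500 | 29.0 | 47.9 |
| cedar | 1.67 | 26.9 | 49.9 |
| cedar | 3.00 | 26.2 | 49.8 |
| cedar | 4.00 | 27.5 | 49.9 |
| cedar | 6.00 | 27.0 | 49.1 |
| maple | 1.25 | 72.2 | 22.4 |
| maple | 2.50 | 72.5 | 21.9 |
| maple | 4.00 | 73.9 | 22.0 |
| maple | 5.00 | 72.5 | 22.5 |
| maple | 6.00 | 72.7 | 21.5 |

(standard deviation of a reading: 0.5 percentage points)

- the reaction counts as stopped when no species that holds the substrate changes by six tenths of a point or more over the second half of the time

- which holds at 6.0 d: what has brought the reaction to rest, or that it has not come to rest (the coupling partner has run out first / forward and back rates have come level / it is still moving / all of the substrate has reacted)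
- how much of the substrate has reacted by 6.0 d
- how much target there is at 6.0 d, in percent of the substrate charged

I read the runs otherwise. Cedar's first reading is still moving, but from 1.67 d on its readings are flat and average 26.9% substrate and 49.7% target, so 23.4% of its substrate stands as something else, which I call side product. If side product takes two coupling partners, target and side product in cedar account for 96.5% of the coupling partner charged, so I expect rest by its exhaustion.

The ratio of side product to target in cedar is 0.472. Maple, charged half as much coupling partner, averages 72.8% substrate and 22.1% target, a ratio of 0.235, half of cedar's, though it holds more substrate. So I take the ratio as proportional to the charged c(coupling partner), at 9.43 /M.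

That gives the partner price, the coupling partner spent per target made, one plus twice the ratio: for the flask 1.47. Put my colleague's answer back in: that much target at this price needs 0.0367 M, more than the 0.0250 M charged. Going round once more, target in the flask falls to charge over price, 34.0%, with 8.01% side product and 42.0% conversion.

The forecast says the coupling partner has run out first, “so the partner ran out”, with conversion 41.5% (39.5% to 44.5%) and target 32.8% (31% to 36.5%), below my figure.

The flask gives: the coupling partner has run out first, conversion 40.2%, target 32.1%.

    substrate + coupling partner → target (k = 11.0 /M/h)
    substrate + 2 coupling partner → side product (k = 250 /M²/h)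
    coupling partner → decomposed reagent (k = 0.0230 /h)

In the flask, the coupling partner used by the target step over that used by the side step is 0.88 at the start and 2.1 at 0.0438 d. So the side step takes the larger part at first and the smaller part by then. The flask's price is 1.56 against my 1.47, with 8.76 × 10⁻⁴ M of decomposed reagent standing there too. My colleague's view comes nearer at low charge but does not hold there: the neighbour with 0.015 M of coupling partner holds less side product than the flask, 3.45%, and its target falls 8 percentage points short of the one-to-one 30.0%, against 18 points short in the flask. My price for that neighbour, 1.28, gives 23.4% target, and the neighbour holds 22.0% at 25.5% conversion.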